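Assumptions (one line each):
- The C11′ hydroxyl is carried as its TBS ether from 12 to 20; small atom-delivering reagents (vinyl Grignard, allyl iodide, ylide, phosphonate, acrylic acid, TBSCl, TBHP) are listed under "Reagents that add atoms" and are not numbered.
- The Ti/tartrate oxidant is taken to follow the usual allylic-alcohol mnemonic for 2-furylcarbinols (L-(+)-tartrate oxidises the (S)-carbinol), and hydride is taken to add to 5 anti to the C6 substituent.

## Structural features

- The target is a 5,6-dihydro-2H-pyran-2-one (ring atoms O1, C2(=O), C3=C4, C5, C6). The C5 oxygen is esterified with a (2E,4E)-11-hydroxy-4,6-dimethyldodeca-2,4-dienoyl chain (C1′–C12′), and C6 carries an (E)-acrylic acid (C7=C8–C9O2H).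
- C5 and C6 are adjacent, both S, and cis on the ring. C6′ (R, allylic methyl) and C11′ (S, carbinol) are 1,6-related and remote from the ring, so they must be set independently.
- C2–C9 are a hidden C2-symmetric unit, (4S,5S)-4,5-dihydroxyocta-2,6-dienedioic acid. The target breaks its symmetry four times: C3=C4 is Z (in the ring) and C7=C8 is E; one carboxyl is a lactone and the other is free; one hydroxyl is in the lactone and the other is acylated.
- Fragile points: the C5 acyloxy group is allylic and γ to the lactone carbonyl, and C6–H is α-oxy and allylic, so base can eliminate to the aromatic 2H-pyran-2-one. A free C5–OH beside the Z-enoate can translactonise to the five-membered butenolide. A free acid and a free secondary alcohol must coexist at the end.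
- The real difficulty is to build the six-membered cis-5-acyloxy-6-alkenyl lactone without offering the system the kinetically preferred γ-lactone, while differentiating four oxygenated termini.
- The feature the key step exploits: C2–C3=C4–C5, with oxygen on C2 and C5 and a Z alkene, attached to the carbinol carbon C6, is the oxidation pattern of a ring-opened 2-furylcarbinol. Furan C5, C4, C3, C2 map onto C2, C3, C4, C5, and the carbinol oxygen becomes O1.

## Logic of the disconnections

In one sentence: the lactone ring arises by a titanium–tartrate kinetic-resolution Achmatowicz ring expansion of 2.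

21 to 20. The O–Si bond at C11′ is cut. The free alcohol would compete as a nucleophile in the acylation, so it stays masked until the end. The forward step must be non-basic.

20 to 19. The C7=C8 bond is cut; C8–C9 come from a simple C3 acrylate-type reagent by cross-metathesis on the C6 vinyl group. This brings in the free acid without a protecting group and only after the last basic step. The forward step must touch the monosubstituted alkene only, not the ring enoate or the dienoate.

19 to 6 and 18. The acyl C1′–O bond to C5 is cut. This divides the target into a C7 core and a C14 acid of similar effort. The forward acylation must be faster than translactonisation of 6.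

6 to 4 via 5. The C5–H bond (hydride) and the oxidation level at C2 are adjusted. Oxidising the lactol first locks the six-membered ring as a lactone before the C5 ketone is reduced, so the new C5 hydroxyl can never close a five-membered lactol. The reduction must deliver hydride anti to the C6 substituent to give the cis pair.

4 to 2 (key). The hemiacetal O1–C bond is opened and the cis-ene-1,4-dicarbonyl is folded back into the furan ring. This removes the ring, the Z alkene, two carbonyl groups and the need for an enantiopure precursor, leaving a racemic furylcarbinol. The forward step must oxidise the furan of one enantiomer only and spare the vinyl group.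

2 to 1. The C6–C7 bond is cut (vinyl nucleophile plus aldehyde). No selectivity is demanded because step 2 selects the enantiomer.

18 to 16 via 17. The C2′=C3′ bond is cut (phosphonate olefination, then ester hydrolysis). The forward step must be E-selective and must not epimerise C6′, which is γ to the enal.

16 to 15. The C4′=C5′ bond is cut (stabilised ylide plus α-branched aldehyde). The forward step must be base-free to keep C6′.

15 to 10 and 12 via 14 and 13. The C8′–C9′ bond is cut; it is made as an alkene by cross-metathesis and then saturated. This splits the two remote stereocentres into two small chiral pieces. The forward step must favour the cross product over the homodimers.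

10 to 7 via 9 and 8. The C6′–C7′ bond is cut (auxiliary-controlled enolate allylation, then reductive removal). The auxiliary must control the enolate face.

12 to 11. The O–Si bond is cut; C11′ is bought as a chiral-pool alcohol.

## Other disconnections considered

Alternative 1: Cut the C1′–O ester bond and the ring C3=C4 bond (ring-closing metathesis); this is the first route that comes to mind. Forward: the diol (3S,4S)-hexa-1,5-diene-3,4-diol A1 would be mono-acylated with 18 to the mono-ester A2, acryloylated to A3, and A3 closed by ring-closing metathesis to 19.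
- A3 holds two vinyl groups, so the acrylate can close on the nearer one to a five-membered butenolide or on the farther one to the six-membered lactone. Ring size rests on a kinetic preference, whereas the hemiacetal of 3 can only be six-membered.
- A1 is a chiral-pool diol of the less accessible enantiomeric series, and its mono-acylation with the most valuable intermediate 18 is statistical.
- 18 would then pass through two more steps, one with ruthenium, before the ring exists. The chosen plan makes the core from an achiral aldehyde in four steps and brings 18 in late.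

Alternative 2: Cut the lactone O1–C2 bond and C3=C4 (Z-selective olefination, then lactonisation of a chiral-pool threo-diol unit). Forward: the acetonide A4, methyl (2Z)-3-[(4S,5S)-2,2-dimethyl-5-vinyl-1,3-dioxolan-4-yl]prop-2-enoate, would be deprotected and lactonised.
- Removing the acetonide frees O5 and O6 together, and a (Z)-γ-hydroxy enoate should close to the five-membered butenolide A5 faster than the δ-hydroxyl closes the six-ring.
- Forcing the δ-lactone needs two different protecting groups on two hydroxyls that are homotopic in the precursor, plus differentiation of the two chain ends.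
- This should cost about twice the steps of the chosen core synthesis and still carries a Z-olefination as a selectivity risk.

Alternative 3: Cut the ring bonds C5–C6 and O1–C2 in one [4+2] step. Forward: a catalytic asymmetric hetero-Diels–Alder reaction between the dienyl ester A6 and the aldehyde A7 would give the cycloadduct A8 with C5 and C6 set cis (endo), followed by oxidation of the acetal carbon to the lactone.
- On paper this is the largest simplification, since ring, both stereocentres and the ester arrive together.
- A (1E,3E)-1-alkoxy-4-acyloxybutadiene of defined geometry is not an established diene class, and its acyloxy-bearing terminus, which must attack the aldehyde, is deactivated.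
- A7 offers a C=C dienophile at least as reactive as its C=O.
- The step would lie beyond known chemistry, while the chosen plan closes the same ring with a known reaction type.

Key step: step 2

## Steps

Step 1
Reactants: 1 furfural
Product: 2 rac-1-(furan-2-yl)prop-2-en-1-ol
Conditions: CH2=CHMgBr (1.1 equiv), THF, −78 → 0 °C; aq NH4Cl
Reagents that add atoms: vinylmagnesium bromide, C=C[Mg]Br
Why: Grignard 1,2-addition to an aldehyde; the racemate is wanted because step 2 selects the enantiomer.

Step 2
Reactants: 2 rac-1-(furan-2-yl)prop-2-en-1-ol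
Product: 4 (2S)-2-ethenyl-6-hydroxy-2H-pyran-3(6H)-one (mixture of anomers), via Z-keto-enal 3 (not isolated)
Conditions: Ti(OiPr)4 (0.15 equiv), L-(+)-DIPT (0.18 equiv), t-BuOOH (0.45 equiv, isooctane), 4 Å MS, CH2Cl2, −20 °C; stopped near 45 % conversion; unreacted (R)-enriched 2 removed by chromatography
Reagents that add atoms: tert-butyl hydroperoxide, CC(C)(C)OO
Why: Kinetic-resolution Achmatowicz rearrangement under titanium–tartrate/TBHP (the Sharpless kinetic-resolution reagent applied to a 2-furylcarbinol, a known reaction type). The titanium-bound alkoxide of the (S)-enantiomer of 2 is the matched case for transfer of the peroxide oxygen to the furan C2=C3 bond next to the carbinol; the resulting 2,3-epoxy-2,3-dihydrofuran collapses to the Z-keto-enal 3, whose Z geometry is inherited from the furan ring. The carbinol oxygen of 3 then adds to the aldehyde in a 6-exo-trig hemiacetalisation, the only ring size open to a 1,5-related OH and CHO, to close the pyranone ring of 4. The carbinol centre (C6 of the target) is not created but selected: by the allylic-alcohol mnemonic, L-(+)-DIPT oxidises the (S)-carbinol and leaves the (R)-carbinol, so with 0.45 equiv of oxidant 4 should arise almost only from (S)-2. The new anomeric centre forms as a mixture and is erased in step 3. The step needs enantiomer discrimination, which the large rate ratio expected for furylcarbinols and the stop near 45 % conversion should secure, and furan-over-vinyl chemoselectivity, which the far higher nucleophilicity of the furan should secure, helped by the fact that vinyl epoxidation is the mismatched pathway for (S)-2 under the same tartrate.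

Step 3
Reactants: 4 (2S)-2-ethenyl-6-hydroxy-2H-pyran-3(6H)-one
Product: 5 (6S)-6-ethenyl-2H-pyran-2,5(6H)-dione
Conditions: Jones reagent (CrO3, aq H2SO4), acetone, 0 °C, 15 min; used crude at once
Reagents that add atoms: none
Why: Jones oxidation of the lactol to the lactone, the standard conversion of Achmatowicz hemiacetals into pyran-2,5-diones, which fixes the six-membered ring before C5 is reduced. C6–H is now α to a ketone and allylic, so 5 is not stored.

Step 4
Reactants: 5 (6S)-6-ethenyl-2H-pyran-2,5(6H)-dione
Product: 6 (5S,6S)-6-ethenyl-5-hydroxy-5,6-dihydro-2H-pyran-2-one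
Conditions: NaBH4, CeCl3·7H2O, MeOH/CH2Cl2, −78 °C
Reagents that add atoms: none
Why: Luche 1,2-reduction of the C5 ketone, which should leave the lactone enoate alone. Hydride should add to the flattened ring on the face anti to the C6 vinyl group (1,2-induction), placing the new C5–OH cis to it (5S); the low temperature should also outrun enolisation of 5.

Step 5
Reactants: 7 (4S)-4-benzyl-3-propanoyl-1,3-oxazolidin-2-one
Product: 9 (4S)-4-benzyl-3-[(2R)-2-methylpent-4-enoyl]-1,3-oxazolidin-2-one, via sodium Z-enolate 8 (not isolated)
Conditions: NaHMDS, THF, −78 °C; allyl iodide, −78 → −45 °C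
Reagents that add atoms: allyl iodide, C=CCI
Why: Evans asymmetric alkylation; the chelated Z-enolate should be allylated on the face opposite the benzyl group, which sets C6′ as R.

Step 6
Reactants: 9 (4S)-4-benzyl-3-[(2R)-2-methylpent-4-enoyl]-1,3-oxazolidin-2-one
Product: 10 (2R)-2-methylpent-4-en-1-ol
Conditions: LiBH4, H2O (1 equiv), Et2O, 0 °C
Reagents that add atoms: none
Why: Reductive cleavage of the imide releases the primary alcohol and the recoverable auxiliary without touching the α-stereocentre.

Step 7
Reactants: 11 (2S)-pent-4-en-2-ol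
Product: 12 tert-butyldimethyl{[(2S)-pent-4-en-2-yl]oxy}silane
Conditions: TBSCl, imidazole, DMF, rt
Reagents that add atoms: tert-butyldimethylsilyl chloride, CC(C)(C)[Si](C)(C)Cl
Why: Standard silylation; the C11′ stereocentre is taken from the chiral pool and is not touched again.

Step 8
Reactants: 10 (2R)-2-methylpent-4-en-1-ol; 12 tert-butyldimethyl{[(2S)-pent-4-en-2-yl]oxy}silane (3 equiv)
Product: 13 (2R,7S)-7-[(tert-butyldimethylsilyl)oxy]-2-methyloct-4-en-1-ol (E/Z mixture)
Conditions: Hoveyda–Grubbs II (3 mol %), 1,4-benzoquinone (10 mol %), CH2Cl2, 40 °C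
Reagents that add atoms: none
Why: Olefin cross-metathesis of two terminal alkenes; the excess of 12 should bias the statistical mixture toward the cross product, and benzoquinone should suppress Ru–H chain walking. The alkene geometry is irrelevant because step 9 removes it.

Step 9
Reactants: 13 (2R,7S)-7-[(tert-butyldimethylsilyl)oxy]-2-methyloct-4-en-1-ol
Product: 14 (2R,7S)-7-[(tert-butyldimethylsilyl)oxy]-2-methyloctan-1-ol
Conditions: H2 (1 atm), 10 % Pd/C, EtOAc, rt
Reagents that add atoms: none
Why: Catalytic hydrogenation of an isolated disubstituted alkene; the silyl ether and both stereocentres are not affected.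

Step 10
Reactants: 14 (2R,7S)-7-[(tert-butyldimethylsilyl)oxy]-2-methyloctan-1-ol
Product: 15 (2R,7S)-7-[(tert-butyldimethylsilyl)oxy]-2-methyloctanal
Conditions: Dess–Martin periodinane, CH2Cl2, 0 °C → rt; used crude
Reagents that add atoms: none
Why: Dess–Martin oxidation under near-neutral conditions should keep the α-stereocentre of the aldehyde.

Step 11
Reactants: 15 (2R,7S)-7-[(tert-butyldimethylsilyl)oxy]-2-methyloctanal
Product: 16 (2E,4R,9S)-9-[(tert-butyldimethylsilyl)oxy]-2,4-dimethyldec-2-enal
Conditions: Ph3P=C(CH3)CHO, toluene, 90 °C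
Reagents that add atoms: 2-(triphenyl-λ5-phosphanylidene)propanal, CC(C=O)=P(c1ccccc1)(c1ccccc1)c1ccccc1
Why: Wittig reaction with a stabilised ylide should give the (E)-trisubstituted enal (C4′=C5′); no external base is present, so C6′ should be kept.

Step 12
Reactants: 16 (2E,4R,9S)-9-[(tert-butyldimethylsilyl)oxy]-2,4-dimethyldec-2-enal
Product: 17 ethyl (2E,4E,6R,11S)-11-[(tert-butyldimethylsilyl)oxy]-4,6-dimethyldodeca-2,4-dienoate
Conditions: (EtO)2P(O)CH2CO2Et, NaH, THF, 0 °C; then 16, 0 °C → rt
Reagents that add atoms: triethyl phosphonoacetate, CCOC(=O)CP(=O)(OCC)OCC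
Why: Horner–Wadsworth–Emmons olefination should form C2′=C3′ with E geometry; the anion is preformed, so no free base should reach the γ-stereocentre C6′.

Step 13
Reactants: 17 ethyl (2E,4E,6R,11S)-11-[(tert-butyldimethylsilyl)oxy]-4,6-dimethyldodeca-2,4-dienoate
Product: 18 (2E,4E,6R,11S)-11-[(tert-butyldimethylsilyl)oxy]-4,6-dimethyldodeca-2,4-dienoic acid
Conditions: LiOH·H2O, THF/MeOH/H2O, rt → 40 °C; then 1 M HCl to pH 3, 0 °C
Reagents that add atoms: lithium hydroxide, [Li+].[OH-]
Why: Saponification of the ethyl ester; the secondary TBS ether and the diene geometry should survive hydroxide and the brief mild acidification.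

Step 14
Reactants: 6 (5S,6S)-6-ethenyl-5-hydroxy-5,6-dihydro-2H-pyran-2-one; 18 (2E,4E,6R,11S)-11-[(tert-butyldimethylsilyl)oxy]-4,6-dimethyldodeca-2,4-dienoic acid
Product: 19 (2S,3S)-2-ethenyl-6-oxo-3,6-dihydro-2H-pyran-3-yl (2E,4E,6R,11S)-11-[(tert-butyldimethylsilyl)oxy]-4,6-dimethyldodeca-2,4-dienoate
Conditions: DCC, DMAP (0.2 equiv), CH2Cl2, 0 °C → rt
Reagents that add atoms: none
Why: Steglich esterification forms the acyl C1′–O bond, so the cis C5 configuration is retained. At this stage C6 carries a vinyl group and not the acrylate, so C6–H should not be acidic enough for elimination to the pyranone in this only basic step on the assembled core.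

Step 15
Reactants: 19 (2S,3S)-2-ethenyl-6-oxo-3,6-dihydro-2H-pyran-3-yl (2E,4E,6R,11S)-11-[(tert-butyldimethylsilyl)oxy]-4,6-dimethyldodeca-2,4-dienoate
Product: 20 (2E)-3-[(2S,3S)-3-{[(2E,4E,6R,11S)-11-[(tert-butyldimethylsilyl)oxy]-4,6-dimethyldodeca-2,4-dienoyl]oxy}-6-oxo-3,6-dihydro-2H-pyran-2-yl]prop-2-enoic acid
Conditions: acrylic acid (8 equiv), Hoveyda–Grubbs II (7 mol %), CH2Cl2, 40 °C
Reagents that add atoms: acrylic acid, C=CC(=O)O
Why: Cross-metathesis of the C6 vinyl group with acrylic acid should give the (E)-acrylic acid directly. The ring enoate, the conjugated C2′=C3′ bond and the trisubstituted C4′=C5′ bond are poor metathesis partners and should stay intact.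

Step 16
Reactants: 20 (2E)-3-[(2S,3S)-3-{[(2E,4E,6R,11S)-11-[(tert-butyldimethylsilyl)oxy]-4,6-dimethyldodeca-2,4-dienoyl]oxy}-6-oxo-3,6-dihydro-2H-pyran-2-yl]prop-2-enoic acid
Product: 21 (2E)-3-[(2S,3S)-3-{[(2E,4E,6R,11S)-11-hydroxy-4,6-dimethyldodeca-2,4-dienoyl]oxy}-6-oxo-3,6-dihydro-2H-pyran-2-yl]prop-2-enoic acid (target)
Conditions: HF·pyridine, THF, 0 °C → rt
Reagents that add atoms: none
Why: Acidic fluoride desilylation frees the C11′ hydroxyl without base, so the allylic C5 ester, the lactone and the C6 stereocentre should not be endangered.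

## Compound list

1 | furfural (furan-2-carbaldehyde) | O=Cc1ccco1 | starting material
2 | rac-1-(furan-2-yl)prop-2-en-1-ol | OC(C=C)c1ccco1 | intermediate
3 | (2Z,5S)-5-hydroxy-4-oxohepta-2,6-dienal | O[C@H](C(=O)/C=C\C=O)C=C | intermediate (not isolated)
4 | (2S)-2-ethenyl-6-hydroxy-2H-pyran-3(6H)-one (anomer mixture) | O=C1C=CC(O)O[C@H]1C=C | intermediate
5 | (6S)-6-ethenyl-2H-pyran-2,5(6H)-dione | O=C1C=CC(=O)O[C@H]1C=C | intermediate
6 | (5S,6S)-6-ethenyl-5-hydroxy-5,6-dihydro-2H-pyran-2-one | O[C@H]1C=CC(=O)O[C@H]1C=C | intermediate
7 | (4S)-4-benzyl-3-propanoyl-1,3-oxazolidin-2-one | CCC(=O)N1[C@@H](Cc2ccccc2)COC1=O | starting material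
8 | sodium (Z)-enolate of 7 | C/C=C(\[O-])N1[C@@H](Cc2ccccc2)COC1=O.[Na+] | intermediate (not isolated)
9 | (4S)-4-benzyl-3-[(2R)-2-methylpent-4-enoyl]-1,3-oxazolidin-2-one | C=CC[C@@H](C)C(=O)N1[C@@H](Cc2ccccc2)COC1=O | intermediate
10 | (2R)-2-methylpent-4-en-1-ol | C=CC[C@@H](C)CO | intermediate
11 | (2S)-pent-4-en-2-ol | C[C@H](O)CC=C | starting material
12 | tert-butyldimethyl{[(2S)-pent-4-en-2-yl]oxy}silane | C[C@H](O[Si](C)(C)C(C)(C)C)CC=C | intermediate
13 | (2R,7S)-7-[(tert-butyldimethylsilyl)oxy]-2-methyloct-4-en-1-ol (E/Z mixture) | OC[C@H](C)CC=CC[C@H](C)O[Si](C)(C)C(C)(C)C | intermediate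
14 | (2R,7S)-7-[(tert-butyldimethylsilyl)oxy]-2-methyloctan-1-ol | OC[C@H](C)CCCC[C@H](C)O[Si](C)(C)C(C)(C)C | intermediate
15 | (2R,7S)-7-[(tert-butyldimethylsilyl)oxy]-2-methyloctanal | O=C[C@H](C)CCCC[C@H](C)O[Si](C)(C)C(C)(C)C | intermediate
16 | (2E,4R,9S)-9-[(tert-butyldimethylsilyl)oxy]-2,4-dimethyldec-2-enal | O=C/C(C)=C/[C@H](C)CCCC[C@H](C)O[Si](C)(C)C(C)(C)C | intermediate
17 | ethyl (2E,4E,6R,11S)-11-[(tert-butyldimethylsilyl)oxy]-4,6-dimethyldodeca-2,4-dienoate | CCOC(=O)/C=C/C(C)=C/[C@H](C)CCCC[C@H](C)O[Si](C)(C)C(C)(C)C | intermediate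
18 | (2E,4E,6R,11S)-11-[(tert-butyldimethylsilyl)oxy]-4,6-dimethyldodeca-2,4-dienoic acid | OC(=O)/C=C/C(C)=C/[C@H](C)CCCC[C@H](C)O[Si](C)(C)C(C)(C)C | intermediate
19 | (2S,3S)-2-ethenyl-6-oxo-3,6-dihydro-2H-pyran-3-yl (2E,4E,6R,11S)-11-[(tert-butyldimethylsilyl)oxy]-4,6-dimethyldodeca-2,4-dienoate | CC(/C=C/C(=O)O[C@H]1C=CC(=O)O[C@H]1C=C)=C\[C@H](C)CCCC[C@H](C)O[Si](C)(C)C(C)(C)C | intermediate
20 | (2E)-3-[(2S,3S)-3-{[(2E,4E,6R,11S)-11-[(tert-butyldimethylsilyl)oxy]-4,6-dimethyldodeca-2,4-dienoyl]oxy}-6-oxo-3,6-dihydro-2H-pyran-2-yl]prop-2-enoic acid | CC(/C=C/C(=O)O[C@H]1C=CC(=O)O[C@H]1/C=C/C(=O)O)=C\[C@H](C)CCCC[C@H](C)O[Si](C)(C)C(C)(C)C | intermediate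
21 | (2E)-3-[(2S,3S)-3-{[(2E,4E,6R,11S)-11-hydroxy-4,6-dimethyldodeca-2,4-dienoyl]oxy}-6-oxo-3,6-dihydro-2H-pyran-2-yl]prop-2-enoic acid (CNP0107712.2) | CC(/C=C/C(=O)O[C@H]1C=CC(=O)O[C@H]1/C=C/C(=O)O)=C\[C@H](C)CCCC[C@H](C)O | target

## Step count and least certain steps

Total step count: 16. Longest linear sequence: 11 steps (7 → 9 → 10 → 13 → 14 → 15 → 16 → 17 → 18 → 19 → 20 → 21; steps 5, 6, 8–16). The core branch from 1 to 6 is four steps.

Step 2 (key step). The most likely failure is incomplete enantiomer discrimination at a useful conversion: oxidation of the (R)-carbinol may begin before the (S)-carbinol is consumed, so the pyranone would carry eroded enantiopurity, and product-mode kinetic resolution cannot correct this afterwards. The titanium Lewis acid may also ionise the doubly activated carbinol. The fallback separates resolution from ring expansion. Starting from 2, the same titanium/TBHP oxidation is run with D-(−)-DIPT to about 60 % conversion. The (R)-carbinol is then consumed as the enantiomeric pyranone (2R)-2-ethenyl-6-hydroxy-2H-pyran-3(6H)-one F2, which is discarded, and (1S)-1-(furan-2-yl)prop-2-en-1-ol F1 is recovered in high enantiopurity as the slow-reacting isomer. F1 is then ring-expanded with the achiral oxidant NBS in buffered aqueous THF (NaHCO3, NaOAc, 0 °C), and the route is rejoined at 4.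

Step 4. The most likely failure is poor facial selectivity of hydride delivery: the enedione ring is nearly flat and a vinyl group is a small control element, so the trans alcohol may form or even predominate. The fallback makes the C5–O bond with inversion instead of retention. Starting from 5, the trans alcohol (5R,6S)-6-ethenyl-5-hydroxy-5,6-dihydro-2H-pyran-2-one F3 (separated from the reduction, or made on purpose with a different hydride) is coupled with 18 under Mitsunobu conditions (PPh3, DIAD, THF, 0 °C). The carboxylate displaces the activated C5 oxygen with inversion, and the route is rejoined at 19. Both C5 epimers of the alcohol thus lead to the same ester.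

Step 14. The most likely failure is slow acyl transfer from the DMAP-activated, conjugated and bulky dienoyl donor to the hindered cis alcohol. While 6 waits in the presence of DMAP it can translactonise to the butenolide, and the activated dienoyl unit can isomerise at C2′=C3′. The fallback changes the bond that joins the halves. Starting from 6, the alcohol is esterified with the small and very reactive diethylphosphonoacetic acid (DCC, CH2Cl2, 0 °C, no DMAP) to give (2S,3S)-2-ethenyl-6-oxo-3,6-dihydro-2H-pyran-3-yl 2-(diethoxyphosphoryl)acetate F4. F4 is then joined to enal 16 by a Horner–Wadsworth–Emmons olefination under Masamune–Roush conditions (LiCl, i-Pr2NEt, MeCN, rt), which forms C2′=C3′ directly. The route is rejoined at 19, and 17 and 18 are no longer needed.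

Step 15. The most likely failure is sluggish initiation at the hindered, oxygen-flanked C6 vinyl group, which would leave time for catalyst decay, Ru–H migration of the double bond, or secondary metathesis at the dienoate. The fallback puts the metathesis before the union, on a small substrate. Starting from 6, cross-metathesis with tert-butyl acrylate (Hoveyda–Grubbs II, CH2Cl2, 40 °C) gives tert-butyl (2E)-3-[(2S,3S)-3-hydroxy-6-oxo-3,6-dihydro-2H-pyran-2-yl]prop-2-enoate F5. F5 is esterified with 18 (DCC, catalytic DMAP, −20 → 0 °C, kept short because C6–H is now γ to an ester) to give tert-butyl (2E)-3-[(2S,3S)-3-{[(2E,4E,6R,11S)-11-[(tert-butyldimethylsilyl)oxy]-4,6-dimethyldodeca-2,4-dienoyl]oxy}-6-oxo-3,6-dihydro-2H-pyran-2-yl]prop-2-enoate F6. One acidolysis (TFA/CH2Cl2/H2O, 0 °C → rt) then removes the tert-butyl ester and the silyl ether together, and the route is rejoined at 21.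

## Further compounds

F1 | step 2 | (1S)-1-(furan-2-yl)prop-2-en-1-ol | O[C@H](c1ccco1)C=C
F2 | step 2 | (2R)-2-ethenyl-6-hydroxy-2H-pyran-3(6H)-one | O=C1C=CC(O)O[C@@H]1C=C
F3 | step 4 | (5R,6S)-6-ethenyl-5-hydroxy-5,6-dihydro-2H-pyran-2-one | O[C@@H]1C=CC(=O)O[C@H]1C=C
F4 | step 14 | (2S,3S)-2-ethenyl-6-oxo-3,6-dihydro-2H-pyran-3-yl 2-(diethoxyphosphoryl)acetate | CCOP(=O)(CC(=O)O[C@H]1C=CC(=O)O[C@H]1C=C)OCC
F5 | step 15 | tert-butyl (2E)-3-[(2S,3S)-3-hydroxy-6-oxo-3,6-dihydro-2H-pyran-2-yl]prop-2-enoate | O[C@H]1C=CC(=O)O[C@H]1/C=C/C(=O)OC(C)(C)C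
F6 | step 15 | tert-butyl (2E)-3-[(2S,3S)-3-{[(2E,4E,6R,11S)-11-[(tert-butyldimethylsilyl)oxy]-4,6-dimethyldodeca-2,4-dienoyl]oxy}-6-oxo-3,6-dihydro-2H-pyran-2-yl]prop-2-enoate | CC(/C=C/C(=O)O[C@H]1C=CC(=O)O[C@H]1/C=C/C(=O)OC(C)(C)C)=C\[C@H](C)CCCC[C@H](C)O[Si](C)(C)C(C)(C)C
A1 | alternative 1 | (3S,4S)-hexa-1,5-diene-3,4-diol | O[C@H]([C@@H](O)C=C)C=C
A2 | alternative 1 | (3S,4S)-4-hydroxyhexa-1,5-dien-3-yl (2E,4E,6R,11S)-11-[(tert-butyldimethylsilyl)oxy]-4,6-dimethyldodeca-2,4-dienoate | CC(/C=C/C(=O)O[C@H]([C@@H](O)C=C)C=C)=C\[C@H](C)CCCC[C@H](C)O[Si](C)(C)C(C)(C)C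
A3 | alternative 1 | (3S,4S)-4-(prop-2-enoyloxy)hexa-1,5-dien-3-yl (2E,4E,6R,11S)-11-[(tert-butyldimethylsilyl)oxy]-4,6-dimethyldodeca-2,4-dienoate | CC(/C=C/C(=O)O[C@H]([C@@H](OC(=O)C=C)C=C)C=C)=C\[C@H](C)CCCC[C@H](C)O[Si](C)(C)C(C)(C)C
A4 | alternative 2 | methyl (2Z)-3-[(4S,5S)-2,2-dimethyl-5-vinyl-1,3-dioxolan-4-yl]prop-2-enoate | COC(=O)/C=C\[C@@H]1OC(C)(C)O[C@H]1C=C
A5 | alternative 2 | (5S)-5-[(1S)-1-hydroxyprop-2-en-1-yl]furan-2(5H)-one | O=C1C=C[C@@H]([C@@H](O)C=C)O1
A6 | alternative 3 | (1E,3E)-4-methoxybuta-1,3-dien-1-yl (2E,4E,6R,11S)-11-[(tert-butyldimethylsilyl)oxy]-4,6-dimethyldodeca-2,4-dienoate | CO/C=C/C=C/OC(=O)/C=C/C(C)=C/[C@H](C)CCCC[C@H](C)O[Si](C)(C)C(C)(C)C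
A7 | alternative 3 | tert-butyl (2E)-4-oxobut-2-enoate | O=C/C=C/C(=O)OC(C)(C)C
A8 | alternative 3 | tert-butyl (2E)-3-[(2S,3S)-3-{[(2E,4E,6R,11S)-11-[(tert-butyldimethylsilyl)oxy]-4,6-dimethyldodeca-2,4-dienoyl]oxy}-6-methoxy-3,6-dihydro-2H-pyran-2-yl]prop-2-enoate (C6 epimers) | CC(/C=C/C(=O)O[C@H]1C=CC(OC)O[C@H]1/C=C/C(=O)OC(C)(C)C)=C\[C@H](C)CCCC[C@H](C)O[Si](C)(C)C(C)(C)C
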